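**Retrosynthetic overview** (labdane numbering throughout)
- The strategy rests on ring B: oxygen on the adjacent carbons C6 and C7, a methyl on C8 and the spiro ether carbon C9 para to C6 are the pattern of a 4-alkyl-2-methoxyphenol with the phenol oxygen at C6.
- Key disconnection: the C9–O bond of ring C, made by oxidative dearomatisation of that phenol with spirolactonisation by its propanoic acid side chain (C11–C13).
- Ring A: C10–C1 by conjugate addition of a homoprenyl group to the dienone, then C4–C5 by cationic closure onto the enol of the C6 ketone.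
- C13: the lactone carbonyl takes up C16 (benzyloxymethyllithium) and then C14–C15 (alkynyl attack on the oxocarbenium ion); ring D closes last by alkynol cycloisomerisation (O–C15).
- Ring order B (arene) → C → A → D; C6/C7 are adjusted late by demethylation at the ketone stage, enol acetylation, α-face reduction and a 1,2-acetyl shift.

Key step: step 5

Remark: the (R,R) antipode of the iodoarene is assumed to give the S spirocentre (its mirror image is used if the sense of induction is the reverse), and the C13 epimers of step 9 are assumed to be separable by chromatography.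

**Step 1**
Reactants: 1 4-bromo-3,5-dimethylphenol; 2 methyl acrylate
Product: 3 methyl (E)-3-(4-hydroxy-2,6-dimethylphenyl)prop-2-enoate
Conditions: Pd(OAc)2 (3 mol%), P(o-tol)3, Et3N, DMF, 120 °C
Reagents that add atoms: none
Why: Heck reaction: zerovalent palladium inserts into the hindered aryl bromide, the acrylate inserts and β-hydride elimination gives the E-cinnamate, the bulky P(o-tol)3 ligand coping with the two ortho methyl groups.

**Step 2**
Reactants: 3 methyl (E)-3-(4-hydroxy-2,6-dimethylphenyl)prop-2-enoate
Product: 4 methyl 3-(4-hydroxy-2,6-dimethylphenyl)propanoate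
Conditions: H2 (1 atm), Pd/C (palladium on carbon), MeOH, rt
Reagents that add atoms: none
Why: Catalytic hydrogenation saturates the conjugated C=C bond and leaves the phenol, the arene and the ester untouched.

**Step 3**
Reactants: 4 methyl 3-(4-hydroxy-2,6-dimethylphenyl)propanoate
Product: 5 methyl 3-(3-bromo-4-hydroxy-2,6-dimethylphenyl)propanoate
Conditions: NBS (1.0 equiv), MeCN, 0 °C
Reagents that add atoms: N-bromosuccinimide, O=C1CCC(=O)N1Br
Why: Electrophilic aromatic bromination: with the para position blocked, the phenol directs one bromine to either of its two equivalent ortho positions, and one equivalent of NBS at 0 °C should hold the reaction at the monobromide.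

**Step 4**
Reactants: 5 methyl 3-(3-bromo-4-hydroxy-2,6-dimethylphenyl)propanoate
Product: 7 3-(4-hydroxy-3-methoxy-2,6-dimethylphenyl)propanoic acid, via methyl ester 6 (not isolated)
Conditions: NaOMe, CuI (10 mol%), MeOH–DMF, 110 °C; then H2O, 60 °C; aq. HCl
Reagents that add atoms: sodium methoxide, [Na+].[O-]C; water, O
Why: Ullmann-type copper-catalysed methoxylation of the ortho-bromophenoxide places the future C7 oxygen between the hydroxyl and a methyl group, and the hydroxide formed on adding water saponifies the methyl ester in the same pot.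

**Step 5**
Reactants: 7 3-(4-hydroxy-3-methoxy-2,6-dimethylphenyl)propanoic acid
Product: 8 (5S)-7-methoxy-6,10-dimethyl-1-oxaspiro[4.5]deca-6,9-diene-2,8-dione
Conditions: (R,R)-2,2'-[(2-iodo-1,3-phenylene)bis(oxy)]bis(N-mesitylpropanamide) (10 mol%), mCPBA (1.3 equiv, slow addition), CH2Cl2–(CF3)2CHOH, −20 °C
Reagents that add atoms: none
Why: Proposed new method: mCPBA oxidises the iodoarene to the trivalent aryl iodane, which exchanges a ligand for the phenol oxygen at C6; as the iodoarene departs, the para carbon C9 turns electrophilic and is captured by the tethered carboxylate, and because C9 is fully substituted the cross-conjugated dienone cannot rearomatise. The closest known reactions are the PhI(OAc)2-mediated para-spirolactonisation of 3-(4-hydroxyphenyl)propanoic acids and the chiral aryl iodide/mCPBA-catalysed enantioselective ortho-spirolactonisation and para-hydroxylative dearomatisation of phenols; new here is enantiocontrol in an intramolecular para closure on a monocyclic phenol. Ring C closes in a 5-exo-trig spirocyclisation through the O–C9 bond. C9 is the only new stereocentre; it is controlled by the chiral iodane held at the C6 oxygen, whose lactamide arms lie unequally over the C7-methoxy and C5-H edges and so should leave one face of C9 open to the carboxylate. The step needs para and not ortho attack, which the tether secures because attack at C5 or C7 would need a bridged or seven-membered transition state. It also needs the phenol to be oxidised before the product, which low temperature and slow addition of the oxidant should secure.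

**Step 6**
Reactants: 8 (5S)-spirolactone dienone; 9 5-bromo-2-methylpent-2-ene
Product: 11 (5S,10S)-7-methoxy-6,10-dimethyl-10-(4-methylpent-3-en-1-yl)-8-[(trimethylsilyl)oxy]-1-oxaspiro[4.5]deca-6,8-dien-2-one, via homoprenylmagnesium bromide 10 (not isolated)
Conditions: 9, Mg, THF, rt; then 8, CuBr·SMe2 (10 mol%), TMSCl, DMPU, THF, −78 → −40 °C; Et3N, pentane, cold filtration, used crude
Reagents that add atoms: chlorotrimethylsilane, C[Si](C)(C)Cl
Why: Copper-catalysed, TMSCl-accelerated conjugate addition of the Grignard reagent should go to C10, the β-carbon of the enone arm that carries no donor (the C7 methoxy group deactivates C8), from the face of the small lactone oxygen and away from the C11 methylene, so that C1 ends cis and the C10 methyl trans to the C9–O bond; silylation of the enolate masks the C6 carbonyl for step 8.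

**Step 7**
Reactants: 12 (tributylstannyl)methanol; 13 benzyl bromide
Product: 14 tributyl[(benzyloxy)methyl]stannane
Conditions: NaH, THF–DMF, 0 °C → rt
Reagents that add atoms: none
Why: Williamson ether synthesis of the sodium alkoxide with benzyl bromide gives the stannane precursor of a hydroxymethyl anion equivalent.

**Step 8**
Reactants: 11 silyl enol ether lactone; 14 tributyl[(benzyloxy)methyl]stannane
Product: 17 (5S,10S)-2-[(benzyloxy)methyl]-2-hydroxy-7-methoxy-6,10-dimethyl-10-(4-methylpent-3-en-1-yl)-1-oxaspiro[4.5]dec-6-en-8-one (anomers at C13), via benzyloxymethyllithium 15 (not isolated), via silyl enol ether hemiketal 16 (not isolated)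
Conditions: 14, n-BuLi, THF, −78 °C; then 11, −78 °C; AcOH; then Bu4NF–AcOH (1:1), THF, 0 °C
Reagents that add atoms: none
Why: Tin–lithium exchange gives the α-alkoxy organolithium, which adds once to the lactone carbonyl C13 at −78 °C (the tetrahedral lithium alkoxide does not collapse) while C6 is protected as its silyl enol ether; buffered fluoride then desilylates the enol ether to the ketone without acid (nucleophilic acyl addition to a lactone, C16–C13 bond).

**Step 9**
Reactants: 17 keto hemiketal; 18 trimethyl[(tributylstannyl)ethynyl]silane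
Product: 19 (2R,5S,10S)-2-[(benzyloxy)methyl]-7-methoxy-6,10-dimethyl-10-(4-methylpent-3-en-1-yl)-2-[(trimethylsilyl)ethynyl]-1-oxaspiro[4.5]dec-6-en-8-one
Conditions: TMSOTf (1.2 equiv), CH2Cl2, −78 → −40 °C; aq. KF
Reagents that add atoms: none
Why: Lewis acid ionisation of the hemiketal gives the C13 oxocarbenium ion (the restored C6 ketone keeps the C9–O bond from ionising), and the alkynylstannane should attack the inside face of the envelope that keeps the quaternary C10 pseudo-equatorial and the planar C8 pseudo-axial, that is syn to C10, which sets 13R (C-alkynylation of a ketose-type hemiketal through its oxocarbenium ion).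

**Step 10**
Reactants: 19 alkynyl spiro ether ketone
Product: 20 (5S,9S,10S,13R)-16-(benzyloxy)-9,13-epoxy-7-methoxy-15-(trimethylsilyl)labd-7-en-14-yn-6-one
Conditions: SnCl4 (2.2 equiv), CH2Cl2, −78 → 0 °C; aq. NaHCO3
Reagents that add atoms: none
Why: Proposed new method: SnCl4 is expected to bind the C6 carbonyl and the C7 methoxy oxygen as a five-membered chelate, which acidifies C5–H and gives a tin enolate with release of HCl; the acid protonates the 3,4-alkene in the Markovnikov sense and the tertiary C4 cation is captured by C5 through a chair transition state (six-membered ring A, 6-endo with respect to the alkene), the trans ring fusion (5α-H) being also the thermodynamic one at the epimerisable C5; the closest known reaction type is the SnCl4-promoted cyclisation of olefinic β-keto esters, a cation–olefin cyclisation ended by a chelated enol, and the chelate here also ties up the methoxy lone pair that could otherwise help the C9–O bond to ionise.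

**Step 11**
Reactants: 20 tricyclic methoxy enone
Product: 21 (5S,9S,10S,13R)-9,13-epoxy-7,16-dihydroxy-15-(trimethylsilyl)labd-7-en-14-yn-6-one
Conditions: BCl3 (4 equiv), CH2Cl2, −78 → −20 °C; aq. NaHCO3
Reagents that add atoms: none
Why: Lewis acid ether cleavage: BCl3 held in the C6 carbonyl/C7 methoxy chelate delivers chloride to the methyl group and, on warming, also cleaves the benzyl ether, all while the C6 ketone keeps the allylic C9–O bond from ionising, which is why the enol ether is unmasked at this oxidation level and not after reduction of C6.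

**Step 12**
Reactants: 21 diosphenol alcohol
Product: 22 (5S,9S,10S,13R)-7-acetoxy-9,13-epoxy-16-hydroxy-15-(trimethylsilyl)labd-7-en-14-yn-6-one
Conditions: Ac2O (1.1 equiv), Et3N, CH2Cl2, −40 → 0 °C
Reagents that add atoms: acetic anhydride, CC(=O)OC(C)=O
Why: Selective O-acylation: the acidic diosphenol hydroxyl should react as its ammonium enolate much faster than the neopentyl C16 alcohol when no acyl-transfer catalyst is present.

**Step 13**
Reactants: 22 enol acetate enone
Product: 23 (5S,6S,9S,10S,13R)-7-acetoxy-9,13-epoxy-15-(trimethylsilyl)labd-7-en-14-yne-6,16-diol (6β-hydroxy)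
Conditions: NaBH4, CeCl3·7H2O, MeOH, −78 °C
Reagents that add atoms: none
Why: Luche reduction: hydride adds 1,2 to the enone carbonyl from the α face, the β face of C6 being blocked by the syn-axial C20 and C19 methyl groups, which should give the axial 6β alcohol.

**Step 14**
Reactants: 23 6β-hydroxy enol acetate
Product: 24 (5S,6S,8S,9R,10S,13R)-6-acetoxy-9,13-epoxy-16-hydroxylabd-14-yn-7-one
Conditions: Bu4NF, THF, −20 → 0 °C; aq. NH4Cl
Reagents that add atoms: none
Why: Fluoride cleaves the alkynyl C–Si bond and, acting as a base, sets off the 1,2 O→O acyl migration from the enol acetate at O7 to the adjacent 6β alkoxide, which is downhill because it frees the C7 ketone; the enol is protonated at C8 and equilibrates to the equatorial 8α-methyl epimer, an 8β methyl being syn-axial to C20 and to the 6β acetate.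

**Step 15**
Reactants: 24 homopropargylic alcohol
Product: 25 (5S,6S,8S,9R,10S,13R)-6-acetoxy-9,13;15,16-diepoxylabd-14-en-7-one (target)
Conditions: Mo(CO)6 (25 mol%), Me3NO (25 mol%), Et3N–Et2O, rt; chromatography on Et3N-treated silica
Reagents that add atoms: none
Why: Alkynol cycloisomerisation through a molybdenum vinylidene: the C16 hydroxyl adds to the electrophilic C15 in a 5-endo closure to give the 2,3-dihydrofuran of ring D under amine-buffered, acid-free conditions, which the allylic spiro enol ether needs.

**Compound list**
1 | 4-bromo-3,5-dimethylphenol | Cc1cc(O)cc(C)c1Br | starting material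
2 | methyl acrylate | C=CC(=O)OC | starting material
3 | methyl (E)-3-(4-hydroxy-2,6-dimethylphenyl)prop-2-enoate | COC(=O)/C=C/c1c(C)cc(O)cc1C | intermediate
4 | methyl 3-(4-hydroxy-2,6-dimethylphenyl)propanoate | COC(=O)CCc1c(C)cc(O)cc1C | intermediate
5 | methyl 3-(3-bromo-4-hydroxy-2,6-dimethylphenyl)propanoate | COC(=O)CCc1c(C)cc(O)c(Br)c1C | intermediate
6 | methyl 3-(4-hydroxy-3-methoxy-2,6-dimethylphenyl)propanoate (not isolated) | COC(=O)CCc1c(C)cc(O)c(OC)c1C | intermediate
7 | 3-(4-hydroxy-3-methoxy-2,6-dimethylphenyl)propanoic acid | COc1c(O)cc(C)c(CCC(=O)O)c1C | intermediate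
8 | (5S)-7-methoxy-6,10-dimethyl-1-oxaspiro[4.5]deca-6,9-diene-2,8-dione (spiro carbon = C9) | COC1=C(C)[C@]2(CCC(=O)O2)C(C)=CC1=O | intermediate
9 | 5-bromo-2-methylpent-2-ene | CC(C)=CCCBr | starting material
10 | (4-methylpent-3-en-1-yl)magnesium bromide (not isolated) | CC(C)=CCC[Mg]Br | intermediate
11 | (5S,10S)-7-methoxy-6,10-dimethyl-10-(4-methylpent-3-en-1-yl)-8-[(trimethylsilyl)oxy]-1-oxaspiro[4.5]deca-6,8-dien-2-one | COC1=C(C)[C@]2(CCC(=O)O2)[C@@](C)(CCC=C(C)C)C=C1O[Si](C)(C)C | intermediate
12 | (tributylstannyl)methanol | CCCC[Sn](CCCC)(CCCC)CO | starting material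
13 | benzyl bromide | BrCc1ccccc1 | starting material
14 | tributyl[(benzyloxy)methyl]stannane | CCCC[Sn](CCCC)(CCCC)COCc1ccccc1 | intermediate
15 | [(benzyloxy)methyl]lithium (not isolated) | [Li]COCc1ccccc1 | intermediate
16 | (5S,10S)-2-[(benzyloxy)methyl]-7-methoxy-6,10-dimethyl-10-(4-methylpent-3-en-1-yl)-8-[(trimethylsilyl)oxy]-1-oxaspiro[4.5]deca-6,8-dien-2-ol, present as its lithium alkoxide, anomers at C13 (not isolated) | COC1=C(C)[C@]2(CCC(O)(COCc3ccccc3)O2)[C@@](C)(CCC=C(C)C)C=C1O[Si](C)(C)C | intermediate
17 | (5S,10S)-2-[(benzyloxy)methyl]-2-hydroxy-7-methoxy-6,10-dimethyl-10-(4-methylpent-3-en-1-yl)-1-oxaspiro[4.5]dec-6-en-8-one, anomers at C13 | COC1=C(C)[C@]2(CCC(O)(COCc3ccccc3)O2)[C@@](C)(CCC=C(C)C)CC1=O | intermediate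
18 | trimethyl[(tributylstannyl)ethynyl]silane | C[Si](C)(C)C#C[Sn](CCCC)(CCCC)CCCC | starting material
19 | (2R,5S,10S)-2-[(benzyloxy)methyl]-7-methoxy-6,10-dimethyl-10-(4-methylpent-3-en-1-yl)-2-[(trimethylsilyl)ethynyl]-1-oxaspiro[4.5]dec-6-en-8-one (C2 = C13) | COC1=C(C)[C@]2(CC[C@](COCc3ccccc3)(C#C[Si](C)(C)C)O2)[C@@](C)(CCC=C(C)C)CC1=O | intermediate
20 | (5S,9S,10S,13R)-16-(benzyloxy)-9,13-epoxy-7-methoxy-15-(trimethylsilyl)labd-7-en-14-yn-6-one | O=C1C(OC)=C(C)[C@]2(CC[C@](COCc3ccccc3)(C#C[Si](C)(C)C)O2)[C@@]2(C)CCCC(C)(C)[C@H]12 | intermediate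
21 | (5S,9S,10S,13R)-9,13-epoxy-7,16-dihydroxy-15-(trimethylsilyl)labd-7-en-14-yn-6-one | O=C1C(O)=C(C)[C@]2(CC[C@](CO)(C#C[Si](C)(C)C)O2)[C@@]2(C)CCCC(C)(C)[C@H]12 | intermediate
22 | (5S,9S,10S,13R)-7-acetoxy-9,13-epoxy-16-hydroxy-15-(trimethylsilyl)labd-7-en-14-yn-6-one | O=C1C(OC(C)=O)=C(C)[C@]2(CC[C@](CO)(C#C[Si](C)(C)C)O2)[C@@]2(C)CCCC(C)(C)[C@H]12 | intermediate
23 | (5S,6S,9S,10S,13R)-7-acetoxy-9,13-epoxy-15-(trimethylsilyl)labd-7-en-14-yne-6,16-diol (6β-OH) | O[C@@H]1C(OC(C)=O)=C(C)[C@]2(CC[C@](CO)(C#C[Si](C)(C)C)O2)[C@@]2(C)CCCC(C)(C)[C@H]12 | intermediate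
24 | (5S,6S,8S,9R,10S,13R)-6-acetoxy-9,13-epoxy-16-hydroxylabd-14-yn-7-one (6β-OAc, 8α-methyl) | CC(=O)O[C@@H]1C(=O)[C@@H](C)[C@]2(CC[C@](CO)(C#C)O2)[C@@]2(C)CCCC(C)(C)[C@H]12 | intermediate
25 | (5S,6S,8S,9R,10S,13R)-6-acetoxy-9,13;15,16-diepoxylabd-14-en-7-one | CC(=O)O[C@@H]1C(=O)[C@@H](C)[C@]2(CC[C@]3(C=COC3)O2)[C@@]2(C)CCCC(C)(C)[C@H]12 | target

**Step count**
Total: 15 steps. Longest linear sequence: 14 steps (steps 1–6 and 8–15); step 7 is a one-step side branch.

**Steps most likely to fail**

Step 5. The chirality of the iodane bound at the C6 oxygen may be passed on only weakly to the remote para carbon, so that the carboxylate attacks both faces of C9. The electron-rich phenol may also be over-oxidised. The fallback sets out from 7: the achiral trivalent iodine reagent PhI(OAc)2 in MeCN–CF3CH2OH at 0 °C effects the known para-spirolactonisation and should give the racemic spirolactone dienone F1. Preparative chromatography on a chiral stationary phase then separates the S enantiomer, which is 8, from the R enantiomer F2, which is set aside. The route is rejoined at 8.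

Step 10. The C4 cation may be diverted before C5 can capture it, by proton loss, by chloride capture or by Prins-type attack of the alkene on the activated C6 carbonyl. The Lewis acid may also ionise the propargylic C13–O bond.

Step 6. Electron transfer from the organocopper species to the dienone may expel the C9 carboxylate and rearomatise ring B, or the addition at the congested C10 may be too slow. The fallback sets out from 8 and avoids reducing metals. Hosomi–Sakurai allylation with allyltrimethylsilane and TiCl4 in CH2Cl2 at −78 °C should give the C10 allyl ketone F3. Hydroboration with catecholborane and RhCl(PPh3)3, which spares the ketone, followed by NaBO3·4H2O gives the primary alcohol F4. Dess–Martin periodinane gives the aldehyde F5. Wittig reaction with the ylide from isopropyltriphenylphosphonium iodide and KN(SiMe3)2 gives the homoprenyl ketone F6. TMSOTf and Et3N convert F6 into the silyl enol ether, and the route is rejoined at 11.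

**Further compounds**
F1 | step 5 | racemic 7-methoxy-6,10-dimethyl-1-oxaspiro[4.5]deca-6,9-diene-2,8-dione | COC1=C(C)C2(CCC(=O)O2)C(C)=CC1=O
F2 | step 5 | (5R)-7-methoxy-6,10-dimethyl-1-oxaspiro[4.5]deca-6,9-diene-2,8-dione | COC1=C(C)[C@@]2(CCC(=O)O2)C(C)=CC1=O
F3 | step 6 | (5S,10S)-7-methoxy-6,10-dimethyl-10-(prop-2-en-1-yl)-1-oxaspiro[4.5]dec-6-ene-2,8-dione | COC1=C(C)[C@]2(CCC(=O)O2)[C@@](C)(CC=C)CC1=O
F4 | step 6 | (5S,10S)-10-(3-hydroxypropyl)-7-methoxy-6,10-dimethyl-1-oxaspiro[4.5]dec-6-ene-2,8-dione | COC1=C(C)[C@]2(CCC(=O)O2)[C@@](C)(CCCO)CC1=O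
F5 | step 6 | 3-[(5S,10S)-7-methoxy-6,10-dimethyl-2,8-dioxo-1-oxaspiro[4.5]dec-6-en-10-yl]propanal | COC1=C(C)[C@]2(CCC(=O)O2)[C@@](C)(CCC=O)CC1=O
F6 | step 6 | (5S,10S)-7-methoxy-6,10-dimethyl-10-(4-methylpent-3-en-1-yl)-1-oxaspiro[4.5]dec-6-ene-2,8-dione | COC1=C(C)[C@]2(CCC(=O)O2)[C@@](C)(CCC=C(C)C)CC1=O
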